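The lactone C3–C4 bond (lignan C8–C8') ties together the α-carbons of two 3-arylpropanoyl units, one carrying the dihydrobenzofuran, the other the aryl glycerol ether. Everything rests on cutting this bond. In the key step the lithium enolates of an N-acyl oxazolidinone (dihydrobenzofuran half) and a methyl ester (glycerol ether half) are joined by one-electron oxidation with Fe(acac)3. Both finished halves are united, lactone C4 is set by the auxiliary, and the unlike imide and ester termini fix the lactone orientation. The precursors are saturated 3-arylpropanoyl compounds whose other functions are only aryl, benzyl and silyl ethers. Reduction, lactonisation with equilibration, desilylation and hydrogenolysis finish the synthesis.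

Key step: step 21

Assumption: the (R)-configured catalyst Rh2(R-PTTL)4 is assigned to the (2S) insertion product by analogy with simpler 2-(benzyloxy)phenyl diazoacetates; if the sense is opposite, the mirror-image catalyst is used.
Assumption: 32 and 33 are drawn as the (2R,3R) epimers; material epimeric at the ester α-carbon has the same constitution, is carried along unseparated and converges in step 23.

**Fragment A (steps 1–13)**

Step 1
Reactants: 1 methyl 3-(4-hydroxy-3-methoxyphenyl)propanoate (methyl dihydroferulate)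
Product: 2 methyl 3-(3-bromo-4-hydroxy-5-methoxyphenyl)propanoate
Conditions: NBS (1.0 equiv), i-Pr2NH (10 mol %), CH2Cl2, 0 °C → rt
Reagents that add atoms: N-bromosuccinimide, O=C1CCC(=O)N1Br
Why: Amine-catalysed electrophilic aromatic bromination delivers bromine through a hydrogen-bonded N-bromoamine to the only free position ortho to the phenol (para is blocked by the side chain), which overrides the competing site para to the methoxy group.

Step 2
Reactants: 3 4-benzyloxy-3-methoxybenzaldehyde
Product: 4 (4-benzyloxy-3-methoxyphenyl)methanol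
Conditions: NaBH4, MeOH, 0 °C
Reagents that add atoms: none
Why: Borohydride reduction of an aromatic aldehyde is fast and leaves the benzyl ether untouched.

Step 3
Reactants: 4 (4-benzyloxy-3-methoxyphenyl)methanol
Product: 5 4-benzyloxy-3-methoxybenzyl chloride
Conditions: SOCl2, CH2Cl2, 0 °C; concentrated and used crude
Reagents that add atoms: thionyl chloride, O=S(Cl)Cl
Why: Deoxychlorination of an electron-rich benzylic alcohol with thionyl chloride runs at 0 °C, and the labile chloride is used at once.

Step 4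
Reactants: 2 methyl 3-(3-bromo-4-hydroxy-5-methoxyphenyl)propanoate; 5 4-benzyloxy-3-methoxybenzyl chloride
Product: 6 methyl 3-{3-bromo-4-[(4-benzyloxy-3-methoxybenzyl)oxy]-5-methoxyphenyl}propanoate
Conditions: K2CO3, DMF, rt
Reagents that add atoms: none
Why: Williamson ether synthesis, in which the acidic bromophenoxide attacks a very reactive benzylic chloride and carbonate is too weak to touch the methyl ester.

Step 5
Reactants: 6 bromoaryl benzyl ether; 7 dimethyl malonate
Product: 8 dimethyl 2-{2-[(4-benzyloxy-3-methoxybenzyl)oxy]-3-methoxy-5-(3-methoxy-3-oxopropyl)phenyl}malonate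
Conditions: Pd(dba)2 (3 mol %), P(t-Bu)3·HBF4 (6 mol %), K3PO4, toluene, 80 °C
Reagents that add atoms: none
Why: Palladium-catalysed malonate α-arylation with a bulky electron-rich trialkylphosphine accepts ortho-alkoxy aryl bromides, and phosphate deprotonates only the malonate, not the side-chain ester.

Step 6
Reactants: 8 aryl malonate
Product: 9 methyl 3-{4-[(4-benzyloxy-3-methoxybenzyl)oxy]-3-methoxy-5-(2-methoxy-2-oxoethyl)phenyl}propanoate
Conditions: LiCl, H2O (2 equiv), DMSO, 120–130 °C
Reagents that add atoms: none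
Why: Krapcho dealkoxycarbonylation removes one malonate ester because only there does loss of CO2 give a stabilised benzylic ester carbanion, so the isolated side-chain ester stays.

Step 7
Reactants: 9 methyl arylacetate
Product: 10 methyl 3-{4-[(4-benzyloxy-3-methoxybenzyl)oxy]-3-(1-diazo-2-methoxy-2-oxoethyl)-5-methoxyphenyl}propanoate
Conditions: p-ABSA, DBU, MeCN, 0 °C → rt
Reagents that add atoms: 4-acetamidobenzenesulfonyl azide (p-ABSA), CC(=O)Nc1ccc(cc1)S(=O)(=O)N=[N+]=[N-]
Why: Regitz diazo transfer, in which DBU deprotonates only the doubly activated arylacetate methylene, so N2 is transferred there and not α to the side-chain ester.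

Step 8
Reactants: 10 aryl diazoacetate
Product: 11 methyl (2S,3R)-2-(4-benzyloxy-3-methoxyphenyl)-7-methoxy-5-(3-methoxy-3-oxopropyl)-2,3-dihydrobenzofuran-3-carboxylate (cis)
Conditions: Rh2(R-PTTL)4 (dirhodium tetrakis[N-phthaloyl-(R)-tert-leucinate], 1 mol %), toluene, −60 °C
Reagents that add atoms: none
Why: Enantioselective intramolecular 1,5 C–H insertion of a donor/acceptor rhodium carbenoid into the activated benzylic ether methylene closes the five-membered ring, the chiral carboxylate ligands choosing one enantiotopic hydrogen (C2, S) and the concerted insertion giving the kinetic cis ester (C3, R).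

Step 9
Reactants: 11 cis diester
Product: 12 methyl (2S,3S)-2-(4-benzyloxy-3-methoxyphenyl)-7-methoxy-5-(3-methoxy-3-oxopropyl)-2,3-dihydrobenzofuran-3-carboxylate (trans)
Conditions: NaOMe (0.5 equiv), MeOH/THF, rt
Reagents that add atoms: none
Why: Base epimerisation through the ester enolate moves the C3 ester to the less crowded trans face (C3 becomes S) while C2 stays fixed, since ring opening by β-elimination would be the reverse of a disfavoured 5-endo-trig closure.

Step 10
Reactants: 12 trans diester
Product: 13 3-[(2S,3S)-2-(4-benzyloxy-3-methoxyphenyl)-7-methoxy-3-(methoxycarbonyl)-2,3-dihydrobenzofuran-5-yl]propanoic acid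
Conditions: Me3SnOH (3 equiv), ClCH2CH2Cl, 70 °C; dilute HCl wash
Reagents that add atoms: trimethyltin hydroxide, C[Sn](C)(C)O
Why: Ester cleavage with trimethyltin hydroxide is governed by steric access, so the unbranched side-chain methyl ester reacts while the α-branched ring ester between two aryl groups is left, and the near-neutral medium avoids β-elimination.

Step 11
Reactants: 13 mono acid
Product: 14 3-[(2S,3R)-2-(4-benzyloxy-3-methoxyphenyl)-3-(hydroxymethyl)-7-methoxy-2,3-dihydrobenzofuran-5-yl]propanoic acid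
Conditions: LiBH4 (3 equiv), THF, 0 °C → rt; aq citric acid
Reagents that add atoms: none
Why: Chemoselective borohydride reduction, in which the first hydride turns the acid into an inert lithium carboxylate and LiBH4 then reduces only the ester, with no change at C3 (the descriptor becomes R by priority change alone).

Step 12
Reactants: 14 hydroxy acid
Product: 16 3-[(2S,3R)-2-(4-benzyloxy-3-methoxyphenyl)-3-(tert-butyldimethylsilyloxymethyl)-7-methoxy-2,3-dihydrobenzofuran-5-yl]propanoic acid, via silyl ester 15 (not isolated)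
Conditions: TBSCl (2.5 equiv), imidazole, DMF, rt; then K2CO3, MeOH/THF/H2O, rt; pH 4 work-up
Reagents that add atoms: tert-butyldimethylsilyl chloride, CC(C)(C)[Si](C)(C)Cl
Why: Standard silylation covers hydroxyl and carboxyl groups alike, and the far more labile silyl ester is then cleaved selectively by mild aqueous carbonate.

Step 13
Reactants: 16 silyl ether acid; 17 (S)-4-benzyloxazolidin-2-one
Product: 19 (S)-4-benzyl-3-{3-[(2S,3R)-2-(4-benzyloxy-3-methoxyphenyl)-3-(tert-butyldimethylsilyloxymethyl)-7-methoxy-2,3-dihydrobenzofuran-5-yl]propanoyl}oxazolidin-2-one (fragment A), via mixed pivalic anhydride 18 (not isolated)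
Conditions: PivCl, Et3N, THF, −20 °C; then LiCl, 17, −20 °C → rt
Reagents that add atoms: pivaloyl chloride, CC(C)(C)C(=O)Cl (its atoms remain only in 18)
Why: Mixed-anhydride N-acylation of the oxazolidinone under LiCl/Et3N activation takes place at the less hindered acyl group and needs no strong base.

**Fragment B (steps 14–20)**

Step 14
Reactants: 1 methyl dihydroferulate; 20 (R)-4-benzyl-3-(chloroacetyl)oxazolidin-2-one
Product: 21 methyl 3-(4-{2-[(R)-4-benzyl-2-oxooxazolidin-3-yl]-2-oxoethoxy}-3-methoxyphenyl)propanoate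
Conditions: K2CO3, MeCN, rt → 40 °C
Reagents that add atoms: none
Why: Williamson-type SN2 O-alkylation, in which the carbonyl-activated primary chloride reacts with the phenoxide faster than either imide carbonyl under mild carbonate conditions.

Step 15
Reactants: 21 aryloxyacetyl imide; 3 4-benzyloxy-3-methoxybenzaldehyde
Product: 24 syn aldol adduct (acyl numbering 2R,3S) methyl 3-(4-{[(1S,2R)-1-(4-benzyloxy-3-methoxyphenyl)-3-[(R)-4-benzyl-2-oxooxazolidin-3-yl]-1-hydroxy-3-oxopropan-2-yl]oxy}-3-methoxyphenyl)propanoate, via dibutylboron enolate 22 (not isolated), via dibutylboron aldolate 23 (not isolated)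
Conditions: Bu2BOTf, i-Pr2NEt, CH2Cl2, −78 → 0 °C; 3, −78 → 0 °C; pH 7 buffer, MeOH, 30% H2O2, 0 °C
Reagents that add atoms: dibutylboron triflate, CCCCB(CCCC)OS(=O)(=O)C(F)(F)F (boron and butyl groups remain only in 22 and 23)
Why: Evans boron aldol, in which soft enolisation touches only the imide and gives the (Z)-enolate, whose chair Zimmerman–Traxler transition state with one face shielded by the (R)-benzyl group sets both new centres as the syn (2R,3S) pair.

Step 16
Reactants: 24 syn aldol adduct
Product: 25 methyl 3-(4-{[(1S,2S)-1-(4-benzyloxy-3-methoxyphenyl)-1,3-dihydroxypropan-2-yl]oxy}-3-methoxyphenyl)propanoate (threo diol)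
Conditions: NaBH4, THF/H2O (4:1), 0 °C → rt
Reagents that add atoms: none
Why: Reductive auxiliary removal, in which aqueous borohydride reduces the activated exocyclic imide carbonyl but not an unactivated methyl ester, and both stereocentres are retained.

Step 17
Reactants: 25 threo diol
Product: 26 methyl 3-(4-{[(1S,2S)-1-(4-benzyloxy-3-methoxyphenyl)-3-(tert-butyldimethylsilyloxy)-1-hydroxypropan-2-yl]oxy}-3-methoxyphenyl)propanoate
Conditions: TBSCl (1.05 equiv), imidazole, CH2Cl2, 0 °C
Reagents that add atoms: tert-butyldimethylsilyl chloride, CC(C)(C)[Si](C)(C)Cl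
Why: Sterically differentiated silylation, since one equivalent of TBSCl reacts at the primary hydroxyl well before the secondary benzylic one.

Step 18
Reactants: 26 primary silyl ether
Product: 27 (1R,2S)-4-nitrobenzoate methyl 3-(4-{[(1R,2S)-1-(4-benzyloxy-3-methoxyphenyl)-3-(tert-butyldimethylsilyloxy)-1-(4-nitrobenzoyloxy)propan-2-yl]oxy}-3-methoxyphenyl)propanoate
Conditions: 4-O2NC6H4CO2H, PPh3, DIAD, toluene, −20 → 0 °C
Reagents that add atoms: 4-nitrobenzoic acid, OC(=O)c1ccc(cc1)[N+](=O)[O-]
Why: Mitsunobu reaction with an acidic carboxylic acid in a non-polar solvent at low temperature favours SN2 displacement of the oxyphosphonium ion and inverts the benzylic centre from S to R (erythro), a transformation known for aryl glycerol β-aryl ethers.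

Step 19
Reactants: 27 nitrobenzoate
Product: 28 methyl 3-(4-{[(1R,2S)-1-(4-benzyloxy-3-methoxyphenyl)-3-(tert-butyldimethylsilyloxy)-1-hydroxypropan-2-yl]oxy}-3-methoxyphenyl)propanoate (erythro alcohol)
Conditions: K2CO3 (0.3 equiv), MeOH, 0 °C → rt
Reagents that add atoms: none
Why: Carbonate-catalysed transesterification removes the activated nitrobenzoate by acyl–oxygen cleavage, so the new configuration is kept and the side-chain methyl ester can only exchange with itself.

Step 20
Reactants: 28 erythro alcohol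
Product: 29 methyl 3-(4-{[(1R,2S)-1-(4-benzyloxy-3-methoxyphenyl)-1,3-bis(tert-butyldimethylsilyloxy)propan-2-yl]oxy}-3-methoxyphenyl)propanoate (fragment B)
Conditions: TBSOTf, 2,6-lutidine, CH2Cl2, −78 → 0 °C
Reagents that add atoms: tert-butyldimethylsilyl triflate, CC(C)(C)[Si](C)(C)OS(=O)(=O)C(F)(F)F
Why: Silyl triflate with a hindered pyridine base silylates the crowded secondary benzylic alcohol quickly at low temperature without ionising it.

**Union and end game (steps 21–25)**

Step 21
Reactants: 19 fragment A imide; 29 fragment B methyl ester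
Product: 32 methyl (2R,3R)-3-{[(S)-4-benzyl-2-oxooxazolidin-3-yl]carbonyl}-2-(ring B benzyl)-4-(dihydrobenzofuran-5-yl)butanoate (fully protected 2,3-dibenzylsuccinate imide ester), via imide lithium enolate 30 (not isolated), via ester lithium enolate 31 (not isolated)
Conditions: 19 (1.0 equiv), 29 (1.5 equiv), LiN(i-Pr)2 (2.6 equiv), THF, −78 °C; Fe(acac)3 (2.6 equiv) in THF, −78 °C → rt
Reagents that add atoms: lithium diisopropylamide, [Li]N(C(C)C)C(C)C (lithium remains only in 30 and 31)
Why: LiN(i-Pr)2 converts both carbonyl compounds into lithium enolates 30 and 31, Fe(acac)3 (trivalent iron) removes one electron from an enolate inside a mixed aggregate, the α-carbonyl radical so formed is trapped by the other enolate, and a second equivalent of oxidant takes the remaining electron to give the 1,4-dicarbonyl compound. The closest known reaction type is the intermolecular oxidative heterocoupling of an N-acyl oxazolidinone enolate with an ester enolate, which has already served for simple dibenzylbutyrolactone lignans. No ring is closed here; the bond made is the future lactone C3–C4 bond. The new centre α to the imide (future C4, R) is controlled by the benzyl group of the (S)-auxiliary on the lithium-chelated (Z)-enolate, bonding taking place on the open face in the same sense as enolate alkylation, whereas the new centre α to the ester (future C3) is not controlled and is corrected in step 23. The step needs cross- over homocoupling, which rests on the unlike oxidation potentials and aggregation of imide and ester enolates and is helped by using the more easily made ester 29 in excess. Chemoselectivity is secured because every other group in 19 and 29 is an aryl, benzyl or silyl ether that neither the amide base nor the mild oxidant attacks.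

Step 22
Reactants: 32 succinate imide ester
Product: 33 methyl (2R,3R)-3-(hydroxymethyl)-2-(ring B benzyl)-4-(dihydrobenzofuran-5-yl)butanoate (protected hydroxy ester)
Conditions: LiBH4 (1.5 equiv), H2O (1.5 equiv), Et2O/THF, 0 °C; crude carried on
Reagents that add atoms: none
Why: Chemoselective hydride reduction of the N-acyl oxazolidinone, whose imide carbonyl is far more electrophilic than the methyl ester, with LiBH4 plus one equivalent of water favouring exocyclic attack on hindered imides and touching no stereocentre.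

Step 23
Reactants: 33 hydroxy ester
Product: 34 protected (3R,4R)-trans-3,4-dibenzylbutyrolactone (three TBS ethers and two phenolic benzyl ethers)
Conditions: DBU, toluene, 80 °C
Reagents that add atoms: none
Why: Base-mediated lactonisation (5-exo-trig acyl substitution of the primary hydroxyl on the methyl ester) followed by enolate equilibration at C3 drives all material to the more stable trans lactone (3R,4R), with C4 as the fixed reference.

Step 24
Reactants: 34 protected lactone
Product: 35 bis(O-benzyl) ether of the target (three free hydroxyl groups)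
Conditions: Bu4NF/AcOH (1:1, 6 equiv), THF, 0 °C → rt
Reagents that add atoms: none
Why: Fluoride desilylation buffered with acetic acid removes all three TBS groups without opening the lactone, and it is done while both phenols are still masked so that no quinone methide can scramble the benzylic centres.

Step 25
Reactants: 35 bis(O-benzyl) ether
Product: 36 target CNP0298853.1
Conditions: H2 (1 atm), 10% Pd/C, EtOAc/EtOH, rt
Reagents that add atoms: none
Why: Catalytic hydrogenolysis of aryl benzyl ethers over Pd/C in neutral solvent at 1 atm is much faster than cleavage of the secondary benzylic alcohol or the cyclic benzylic ether, so stopping after two equivalents of hydrogen should give the target.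

**Compound list**

1 | methyl 3-(4-hydroxy-3-methoxyphenyl)propanoate | COC(=O)CCc1ccc(O)c(OC)c1 | starting material
2 | methyl 3-(3-bromo-4-hydroxy-5-methoxyphenyl)propanoate | COC(=O)CCc1cc(Br)c(O)c(OC)c1 | intermediate
3 | 4-benzyloxy-3-methoxybenzaldehyde | O=Cc1ccc(OCc2ccccc2)c(OC)c1 | starting material
4 | (4-benzyloxy-3-methoxyphenyl)methanol | OCc1ccc(OCc2ccccc2)c(OC)c1 | intermediate
5 | 4-benzyloxy-3-methoxybenzyl chloride | ClCc1ccc(OCc2ccccc2)c(OC)c1 | intermediate
6 | bromoaryl benzyl ether | COC(=O)CCc1cc(Br)c(OCc2ccc(OCc3ccccc3)c(OC)c2)c(OC)c1 | intermediate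
7 | dimethyl malonate | COC(=O)CC(=O)OC | starting material
8 | aryl malonate | COC(=O)CCc1cc(C(C(=O)OC)C(=O)OC)c(OCc2ccc(OCc3ccccc3)c(OC)c2)c(OC)c1 | intermediate
9 | methyl arylacetate | COC(=O)CCc1cc(CC(=O)OC)c(OCc2ccc(OCc3ccccc3)c(OC)c2)c(OC)c1 | intermediate
10 | aryl diazoacetate | COC(=O)CCc1cc(C(=[N+]=[N-])C(=O)OC)c(OCc2ccc(OCc3ccccc3)c(OC)c2)c(OC)c1 | intermediate
11 | cis-(2S,3R)-dihydrobenzofuran diester | COC(=O)CCc1cc(OC)c2c(c1)[C@@H](C(=O)OC)[C@@H](c1ccc(OCc3ccccc3)c(OC)c1)O2 | intermediate
12 | trans-(2S,3S)-dihydrobenzofuran diester | COC(=O)CCc1cc(OC)c2c(c1)[C@H](C(=O)OC)[C@@H](c1ccc(OCc3ccccc3)c(OC)c1)O2 | intermediate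
13 | trans-(2S,3S) side-chain acid, ring ester kept | OC(=O)CCc1cc(OC)c2c(c1)[C@H](C(=O)OC)[C@@H](c1ccc(OCc3ccccc3)c(OC)c1)O2 | intermediate
14 | (2S,3R) hydroxy acid | OC(=O)CCc1cc(OC)c2c(c1)[C@H](CO)[C@@H](c1ccc(OCc3ccccc3)c(OC)c1)O2 | intermediate
15 | tert-butyldimethylsilyl ester of 16 | CC(C)(C)[Si](C)(C)OC(=O)CCc1cc(OC)c2c(c1)[C@H](CO[Si](C)(C)C(C)(C)C)[C@@H](c1ccc(OCc3ccccc3)c(OC)c1)O2 | intermediate
16 | (2S,3R) silyl ether acid | OC(=O)CCc1cc(OC)c2c(c1)[C@H](CO[Si](C)(C)C(C)(C)C)[C@@H](c1ccc(OCc3ccccc3)c(OC)c1)O2 | intermediate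
17 | (S)-4-benzyloxazolidin-2-one | O=C1N[C@@H](Cc2ccccc2)CO1 | starting material
18 | mixed pivalic anhydride of 16 | CC(C)(C)C(=O)OC(=O)CCc1cc(OC)c2c(c1)[C@H](CO[Si](C)(C)C(C)(C)C)[C@@H](c1ccc(OCc3ccccc3)c(OC)c1)O2 | intermediate
19 | fragment A, trans-dihydrobenzofuran acyl (S)-oxazolidinone | O=C(CCc1cc(OC)c2c(c1)[C@H](CO[Si](C)(C)C(C)(C)C)[C@@H](c1ccc(OCc3ccccc3)c(OC)c1)O2)N1[C@@H](Cc2ccccc2)COC1=O | intermediate
20 | (R)-4-benzyl-3-(chloroacetyl)oxazolidin-2-one | ClCC(=O)N1[C@H](Cc2ccccc2)COC1=O | starting material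
21 | aryloxyacetyl (R)-oxazolidinone | COC(=O)CCc1ccc(OCC(=O)N2[C@H](Cc3ccccc3)COC2=O)c(OC)c1 | intermediate
22 | (Z)-dibutylboron enolate of 21 | CCCCB(CCCC)O/C(=C\Oc1ccc(CCC(=O)OC)cc1OC)N1[C@H](Cc2ccccc2)COC1=O | intermediate
23 | dibutylboron aldolate of 24 | COc1cc([C@H](OB(CCCC)CCCC)[C@H](C(=O)N2[C@H](Cc3ccccc3)COC2=O)Oc2ccc(CCC(=O)OC)cc2OC)ccc1OCc1ccccc1 | intermediate
24 | syn (2R,3S) glycolate aldol adduct | COc1cc([C@H](O)[C@H](C(=O)N2[C@H](Cc3ccccc3)COC2=O)Oc2ccc(CCC(=O)OC)cc2OC)ccc1OCc1ccccc1 | intermediate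
25 | threo (1S,2S) diol | COc1cc([C@H](O)[C@H](CO)Oc2ccc(CCC(=O)OC)cc2OC)ccc1OCc1ccccc1 | intermediate
26 | threo (1S,2S) primary silyl ether | COc1cc([C@H](O)[C@H](CO[Si](C)(C)C(C)(C)C)Oc2ccc(CCC(=O)OC)cc2OC)ccc1OCc1ccccc1 | intermediate
27 | erythro (1R,2S) 4-nitrobenzoate | COc1cc([C@@H](OC(=O)c2ccc(cc2)[N+](=O)[O-])[C@H](CO[Si](C)(C)C(C)(C)C)Oc2ccc(CCC(=O)OC)cc2OC)ccc1OCc1ccccc1 | intermediate
28 | erythro (1R,2S) alcohol | COc1cc([C@@H](O)[C@H](CO[Si](C)(C)C(C)(C)C)Oc2ccc(CCC(=O)OC)cc2OC)ccc1OCc1ccccc1 | intermediate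
29 | fragment B, erythro (1R,2S) bis-silyl ether methyl ester | COc1cc([C@@H](O[Si](C)(C)C(C)(C)C)[C@H](CO[Si](C)(C)C(C)(C)C)Oc2ccc(CCC(=O)OC)cc2OC)ccc1OCc1ccccc1 | intermediate
30 | (Z)-lithium enolate of 19 | [Li]O/C(=C\Cc1cc(OC)c2c(c1)[C@H](CO[Si](C)(C)C(C)(C)C)[C@@H](c1ccc(OCc3ccccc3)c(OC)c1)O2)N1[C@@H](Cc2ccccc2)COC1=O | intermediate
31 | lithium enolate of 29 (double-bond geometry left open) | COc1cc([C@@H](O[Si](C)(C)C(C)(C)C)[C@H](CO[Si](C)(C)C(C)(C)C)Oc2ccc(CC=C(OC)O[Li])cc2OC)ccc1OCc1ccccc1 | intermediate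
32 | (2R,3R) 2,3-dibenzylsuccinate imide ester | COc1cc([C@@H](O[Si](C)(C)C(C)(C)C)[C@H](CO[Si](C)(C)C(C)(C)C)Oc2ccc(C[C@@H](C(=O)OC)[C@H](C(=O)N3[C@@H](Cc4ccccc4)COC3=O)Cc3cc(OC)c4c(c3)[C@H](CO[Si](C)(C)C(C)(C)C)[C@@H](c3ccc(OCc5ccccc5)c(OC)c3)O4)cc2OC)ccc1OCc1ccccc1 | intermediate
33 | (2R,3R) hydroxy ester | COc1cc([C@@H](O[Si](C)(C)C(C)(C)C)[C@H](CO[Si](C)(C)C(C)(C)C)Oc2ccc(C[C@@H](C(=O)OC)[C@H](CO)Cc3cc(OC)c4c(c3)[C@H](CO[Si](C)(C)C(C)(C)C)[C@@H](c3ccc(OCc5ccccc5)c(OC)c3)O4)cc2OC)ccc1OCc1ccccc1 | intermediate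
34 | protected (3R,4R)-trans-dibenzylbutyrolactone | COc1cc([C@@H](O[Si](C)(C)C(C)(C)C)[C@H](CO[Si](C)(C)C(C)(C)C)Oc2ccc(C[C@H]3C(=O)OC[C@@H]3Cc3cc(OC)c4c(c3)[C@H](CO[Si](C)(C)C(C)(C)C)[C@@H](c3ccc(OCc5ccccc5)c(OC)c3)O4)cc2OC)ccc1OCc1ccccc1 | intermediate
35 | bis(O-benzyl) ether of the target | COc1cc([C@@H](O)[C@H](CO)Oc2ccc(C[C@H]3C(=O)OC[C@@H]3Cc3cc(OC)c4c(c3)[C@H](CO)[C@@H](c3ccc(OCc5ccccc5)c(OC)c3)O4)cc2OC)ccc1OCc1ccccc1 | intermediate
36 | CNP0298853.1 | COc1cc([C@@H](O)[C@H](CO)Oc2ccc(C[C@H]3C(=O)OC[C@@H]3Cc3cc(OC)c4c(c3)[C@H](CO)[C@@H](c3ccc(O)c(OC)c3)O4)cc2OC)ccc1O | target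

**Step count**

Total step count: 25.
Longest linear sequence: 17 steps (from 3 through steps 2–13, then steps 21–25).

**Steps most likely to fail**

Step 21. Homocoupling of either enolate, proton return and self-condensation of the methyl ester enolate may consume the partners faster than cross-coupling. Facial shielding may also weaken with arms of this size.
- The fallback sets out from 19 and comes back at 34. It replaces the coupling by two classical enolate alkylations.
- Imide 19 is deprotonated with NaN(SiMe3)2 (THF, −78 °C) and alkylated with methyl bromoacetate on the face away from the auxiliary benzyl group to give the succinate imide F1. LiBH4/H2O gives the hydroxy ester F2, and DBU closes it to the (R)-4-substituted butyrolactone F3.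
- The ring B arm is made as a benzylic bromide by running steps 14 to 20 on commercial methyl vanillate (COC(=O)c1ccc(O)c(OC)c1) in place of 1. Alkylation with 20 gives the aryloxyacetyl imide F4, and boron aldol addition to 3 gives the syn adduct F5. NaBH4 gives the threo diol F6, TBSCl the primary silyl ether F7, Mitsunobu inversion the nitrobenzoate F8, methanolysis the erythro alcohol F9, and TBSOTf the bis-silyl ether F10.
- i-Bu2AlH then gives the benzylic alcohol F11 and CBr4/PPh3 the benzylic bromide F12.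
- Enolisation of F3 with LiN(SiMe3)2 and alkylation with F12 anti to the C4 substituent should give 34 directly.

Step 8. The strongly donor-substituted benzylic C–H bond may react through a stepwise hydride-shift pathway, or the ether oxygen may be captured as an oxonium ylide. Either would erode enantio- and cis-selectivity.
- The fallback sets out from 10 and comes back at 12. It gives up catalyst control and separates enantiomers instead.
- Achiral Rh2(OAc)4 (CH2Cl2, rt) closes the ring to 11 together with the mirror-image cis diester F13.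
- NaOMe/MeOH converts this mixture into 12 and the mirror-image trans diester F14.
- Preparative chromatography on a cellulose carbamate chiral stationary phase delivers 12.

Step 18. Ionisation of the oxyphosphonium ion of this 4-alkoxybenzylic alcohol to a stabilised cation may compete with direct displacement, so that inversion is incomplete.
- The fallback sets out from 25 and comes back at 29. The external carboxylate is replaced by an internal nucleophile whose ring constraint favours the erythro series whether displacement is direct or passes through the cation.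
- Diol 25 is acylated at the primary hydroxyl with Boc2O (cat. DMAP, CH2Cl2, 0 °C) to the tert-butyl carbonate F15.
- MsCl/Et3N gives the benzylic mesylate F16. This is displaced as it forms by the carbonate carbonyl oxygen, with loss of isobutene, to give the trans-4-aryl-5-aryloxy-1,3-dioxan-2-one F17 (both substituents equatorial, 1R,2S in the glycerol numbering).
- K2CO3/MeOH releases the erythro diol F18.
- TBSOTf (2.5 equiv)/2,6-lutidine silylates both hydroxyls to 29.

**Further compounds**

F1 | step 21 | methyl (3R)-3-{[(S)-4-benzyl-2-oxooxazolidin-3-yl]carbonyl}-4-(protected dihydrobenzofuran-5-yl)butanoate | COC(=O)C[C@H](C(=O)N1[C@@H](Cc2ccccc2)COC1=O)Cc1cc(OC)c2c(c1)[C@H](CO[Si](C)(C)C(C)(C)C)[C@@H](c1ccc(OCc3ccccc3)c(OC)c1)O2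
F2 | step 21 | methyl (3R)-3-(hydroxymethyl)-4-(protected dihydrobenzofuran-5-yl)butanoate | COC(=O)C[C@H](CO)Cc1cc(OC)c2c(c1)[C@H](CO[Si](C)(C)C(C)(C)C)[C@@H](c1ccc(OCc3ccccc3)c(OC)c1)O2
F3 | step 21 | (R)-4-[(protected dihydrobenzofuran-5-yl)methyl]dihydrofuran-2(3H)-one | C1C(=O)OC[C@@H]1Cc1cc(OC)c2c(c1)[C@H](CO[Si](C)(C)C(C)(C)C)[C@@H](c1ccc(OCc3ccccc3)c(OC)c1)O2
F4 | step 21 | methyl 4-{2-[(R)-4-benzyl-2-oxooxazolidin-3-yl]-2-oxoethoxy}-3-methoxybenzoate | COC(=O)c1ccc(OCC(=O)N2[C@H](Cc3ccccc3)COC2=O)c(OC)c1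
F5 | step 21 | syn (2R,3S) aldol adduct of F4 with 3 | COc1cc([C@H](O)[C@H](C(=O)N2[C@H](Cc3ccccc3)COC2=O)Oc2ccc(C(=O)OC)cc2OC)ccc1OCc1ccccc1
F6 | step 21 | threo (1S,2S) diol, benzoate series | COc1cc([C@H](O)[C@H](CO)Oc2ccc(C(=O)OC)cc2OC)ccc1OCc1ccccc1
F7 | step 21 | threo primary silyl ether, benzoate series | COc1cc([C@H](O)[C@H](CO[Si](C)(C)C(C)(C)C)Oc2ccc(C(=O)OC)cc2OC)ccc1OCc1ccccc1
F8 | step 21 | erythro (1R,2S) 4-nitrobenzoate, benzoate series | COc1cc([C@@H](OC(=O)c2ccc(cc2)[N+](=O)[O-])[C@H](CO[Si](C)(C)C(C)(C)C)Oc2ccc(C(=O)OC)cc2OC)ccc1OCc1ccccc1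
F9 | step 21 | erythro (1R,2S) alcohol, benzoate series | COc1cc([C@@H](O)[C@H](CO[Si](C)(C)C(C)(C)C)Oc2ccc(C(=O)OC)cc2OC)ccc1OCc1ccccc1
F10 | step 21 | erythro bis-silyl ether, benzoate series | COc1cc([C@@H](O[Si](C)(C)C(C)(C)C)[C@H](CO[Si](C)(C)C(C)(C)C)Oc2ccc(C(=O)OC)cc2OC)ccc1OCc1ccccc1
F11 | step 21 | ring B benzylic alcohol | COc1cc([C@@H](O[Si](C)(C)C(C)(C)C)[C@H](CO[Si](C)(C)C(C)(C)C)Oc2ccc(CO)cc2OC)ccc1OCc1ccccc1
F12 | step 21 | ring B benzylic bromide | COc1cc([C@@H](O[Si](C)(C)C(C)(C)C)[C@H](CO[Si](C)(C)C(C)(C)C)Oc2ccc(CBr)cc2OC)ccc1OCc1ccccc1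
F13 | step 8 | (2R,3S) mirror image of cis diester 11 | COC(=O)CCc1cc(OC)c2c(c1)[C@H](C(=O)OC)[C@H](c1ccc(OCc3ccccc3)c(OC)c1)O2
F14 | step 8 | (2R,3R) mirror image of trans diester 12 | COC(=O)CCc1cc(OC)c2c(c1)[C@@H](C(=O)OC)[C@H](c1ccc(OCc3ccccc3)c(OC)c1)O2
F15 | step 18 | threo (1S,2S) primary tert-butyl carbonate | COc1cc([C@H](O)[C@H](COC(=O)OC(C)(C)C)Oc2ccc(CCC(=O)OC)cc2OC)ccc1OCc1ccccc1
F16 | step 18 | threo benzylic mesylate of F15 | COc1cc([C@H](OS(C)(=O)=O)[C@H](COC(=O)OC(C)(C)C)Oc2ccc(CCC(=O)OC)cc2OC)ccc1OCc1ccccc1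
F17 | step 18 | trans-4-aryl-5-aryloxy-1,3-dioxan-2-one (erythro cyclic carbonate) | COc1cc([C@H]3OC(=O)OC[C@@H]3Oc2ccc(CCC(=O)OC)cc2OC)ccc1OCc1ccccc1
F18 | step 18 | erythro (1R,2S) diol | COc1cc([C@@H](O)[C@H](CO)Oc2ccc(CCC(=O)OC)cc2OC)ccc1OCc1ccccc1
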